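**Plan**

- Numbering and enabling feature: ring B is C1 (CH bearing the 4-hydroxyphenyl group), C2 (CH–aroyl), C3 (alkene C–aroyl), C4 (alkene CH), C4a and C8a (shared with catechol ring A). The two aroyl carbonyls sit on the neighbouring carbons C2 and C3, so O=C–C2–C3–C=O is a 1,4-diketone, the pattern left by oxidative union of two aryl ketone enol ethers.
- Cuts, in order: the seven O–CH3 bonds; the C3=C4 double bond (back to a C4-methoxy tetralin); C2–C3 (anodic coupling across an eleven-membered diisopropylsilylene bis(Z-enol ether)); the two Si–O bonds; C3–C4 (Mukaiyama addition to an aryl dimethyl acetal); C1–C8a (rhodium-catalysed asymmetric arylation of a chalcone); the chalcone C=C.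
- Forward: chalcone and arylboronate are joined at C1–C8a, C3–C4 attaches the second ketone arm, the silylene bridge closes a temporary eleven-membered ring, ring B is closed across it by C2–C3, the alkene is unveiled and the phenols are freed. All four arenes are bought.
- Stereochemistry: C1 (R) comes from the chiral diene–rhodium catalyst. C2 (S, trans to C1) follows from C1, kinetically in the coupling and thermodynamically on base treatment. The sp3 centres at C3 and C4 are transient.

Key step: step 8

Remark (assumption): the methoxy-bearing carbon made in step 6 (later C4) is not controlled. Both epimers are carried together and converge in step 9; names and SMILES show one epimer for definiteness.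

**Route**

Step 1
Reactants: 1 2',4'-dimethoxyacetophenone; 2 4-methoxybenzaldehyde
Product: 3 (E)-1-(2,4-dimethoxyphenyl)-3-(4-methoxyphenyl)prop-2-en-1-one
Conditions: KOH, EtOH, rt
Reagents that add atoms: none
Why: Claisen–Schmidt condensation of the methyl ketone enolate with the non-enolisable aldehyde, followed by E1cB dehydration, should give the thermodynamically favoured E-chalcone.

Step 2
Reactants: 4 2-bromo-4,5-dimethoxybenzaldehyde
Product: 5 1-bromo-2-(dimethoxymethyl)-4,5-dimethoxybenzene
Conditions: HC(OMe)3, p-TsOH (cat.), MeOH, 50 °C; then Et3N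
Reagents that add atoms: trimethyl orthoformate COC(OC)OC; methanol CO
Why: Acid-catalysed acetalisation, driven by the orthoformate as water scavenger, masks the aldehyde as the dimethyl acetal that survives the basic metal-catalysed steps and later serves as the oxocarbenium precursor.

Step 3
Reactants: 5 1-bromo-2-(dimethoxymethyl)-4,5-dimethoxybenzene
Product: 6 2-[2-(dimethoxymethyl)-4,5-dimethoxyphenyl]-4,4,5,5-tetramethyl-1,3,2-dioxaborolane
Conditions: B2pin2, PdCl2(dppf) (cat.), KOAc, 1,4-dioxane, 90 °C
Reagents that add atoms: bis(pinacolato)diboron CC1(C)OB(OC1(C)C)B1OC(C)(C)C(C)(C)O1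
Why: Miyaura borylation (oxidative addition of the aryl bromide, acetate-assisted transmetalation from the diboron, reductive elimination) is reliable for electron-rich ortho-substituted aryl bromides and leaves the acetal untouched under the weakly basic conditions.

Step 4
Reactants: 3 (E)-1-(2,4-dimethoxyphenyl)-3-(4-methoxyphenyl)prop-2-en-1-one; 6 2-[2-(dimethoxymethyl)-4,5-dimethoxyphenyl]-4,4,5,5-tetramethyl-1,3,2-dioxaborolane
Product: 7 (3R)-3-[2-(dimethoxymethyl)-4,5-dimethoxyphenyl]-1-(2,4-dimethoxyphenyl)-3-(4-methoxyphenyl)propan-1-one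
Conditions: [RhCl(C2H4)2]2 (cat.), (R,R)-Ph-bod* [(1R,4R)-2,5-diphenylbicyclo[2.2.2]octa-2,5-diene], KOH (aq), 1,4-dioxane, 60 °C
Reagents that add atoms: none
Why: Hayashi–Miyaura asymmetric 1,4-addition, in which the aryl–rhodium species formed by transmetalation from 6 delivers the aryl group to the Re face of C3 of chalcone 3 inside the C2-symmetric diene pocket, should set C1 as R; the (R,R) ligand is chosen by analogy with the facial sense this diene family shows for E-enones, and the mirror-image ligand would be taken if a model addition showed the opposite sense.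

Step 5
Reactants: 1 2',4'-dimethoxyacetophenone
Product: 8 {[1-(2,4-dimethoxyphenyl)ethenyl]oxy}trimethylsilane
Conditions: TMSOTf, Et3N, CH2Cl2, 0 °C
Reagents that add atoms: trimethylsilyl trifluoromethanesulfonate C[Si](C)(C)OS(=O)(=O)C(F)(F)F
Why: Soft enolisation (O-silylation of the carbonyl by the silyl triflate, then deprotonation of the silyloxocarbenium ion by the amine) is the standard preparation of the trimethylsilyl enol ether of an aryl methyl ketone.

Step 6
Reactants: 7 (3R)-3-[2-(dimethoxymethyl)-4,5-dimethoxyphenyl]-1-(2,4-dimethoxyphenyl)-3-(4-methoxyphenyl)propan-1-one; 8 {[1-(2,4-dimethoxyphenyl)ethenyl]oxy}trimethylsilane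
Product: 9 (3R)-3-{2-[(1R)-3-(2,4-dimethoxyphenyl)-1-methoxy-3-oxopropyl]-4,5-dimethoxyphenyl}-1-(2,4-dimethoxyphenyl)-3-(4-methoxyphenyl)propan-1-one (drawn epimer; its epimer at the methoxy carbon accompanies it)
Conditions: TMSOTf (10 mol %), CH2Cl2, −78 °C
Reagents that add atoms: none
Why: Mukaiyama aldol-type addition to an acetal, in which catalytic silyl triflate ionises the electron-rich benzylic dimethyl acetal to an oxocarbenium ion that the enol silane captures at −78 °C while the unactivated ketone of 7 stays inert, should give the β-methoxy ketone; the new centre is remote from C1 and is not controlled.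

Step 7
Reactants: 9 the diketone of step 6; 10 diisopropylsilyl bis(trifluoromethanesulfonate)
Product: 11 eleven-membered cyclic diisopropylsilylene bis(Z-enol ether) of 9 (ring sequence Si–O–C(Ar)=C2H–C1H(4-methoxyphenyl)–C8a–C4a–C4H(OMe)–C3H=C(Ar)–O, Ar = 2,4-dimethoxyphenyl, C4a–C8a being a bond of the 4,5-dimethoxybenzene ring; 1R,4R; both enol ethers Z)
Conditions: Et3N, CH2Cl2, high dilution (slow addition of 9 and 10), 0 °C to rt
Reagents that add atoms: none
Why: Double soft enolisation with a bifunctional silyl triflate, the second O-silylation being intramolecular under high dilution, should bridge the two ketones as a cyclic silylene bis(enol ether), ketones of the type ArCOCH2R giving Z-enol ethers because the E isomers suffer allylic strain between the aryl group and the β-substituent.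

Step 8
Reactants: 11 the cyclic silylene bis(Z-enol ether) of step 7
Product: 13 tetralin diketone [(1R,2S,3R,4R)-4,6,7-trimethoxy-1-(4-methoxyphenyl)-1,2,3,4-tetrahydronaphthalene-2,3-diyl]bis[(2,4-dimethoxyphenyl)methanone], via silicon-bridged bis(oxocarbenium) dication 12 (not isolated)
Conditions: reticulated vitreous carbon anode, Pt cathode, undivided cell, constant current (about 2.1 F/mol), LiClO4 (0.1 M), 2,6-lutidine, MeCN–MeOH (4:1), 0 °C
Reagents that add atoms: none
Why: Proposed new method: one-electron oxidation of one aryl silyl enol ether at the anode should give a radical cation whose β-carbon (C2) is attacked by the β-carbon (C3) of the second enol ether lying across the eleven-membered ring, a second electron transfer gives the bridged dication 12, and methanol then removes silicon as iPr2Si(OMe)2 to release both ketones. The closest known reaction types are the oxidative coupling of silicon-tethered bis(enol ethers) to 1,4-diketones by (NH4)2Ce(NO3)6 and anodic enol ether radical-cation cyclisations, neither of which has been carried out transannularly in a preformed silylene macrocycle. Ring B closes in a 6-exo-trig mode (C2 adds to C3, the C3=C(O) bond lying outside the new six-membered ring), the seven-membered siladioxepane of 12 being only the contracted tether. C2 is controlled by the C1 stereocentre, the new bond forming on the enol ether face anti to the 4-methoxyphenyl group, and C3 by the Z,Z geometry locked by the silylene bridge, which should favour the trans (diequatorial) placement of the two acyl carbons; C3 is erased and C2 can still be corrected in step 9. The step needs the enol ethers to be oxidised ahead of the veratrole and anisole rings and of the product, which the 2,4-dimethoxyphenyl donors on both enol ethers, a charge limited to about 2 F/mol and 2,6-lutidine as proton trap should secure.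

Step 9
Reactants: 13 the tetralin diketone of step 8
Product: 14 [(1R,2S)-6,7-dimethoxy-1-(4-methoxyphenyl)-1,2-dihydronaphthalene-2,3-diyl]bis[(2,4-dimethoxyphenyl)methanone]
Conditions: DBU, THF, rt to 40 °C, argon
Reagents that add atoms: none
Why: E1cB elimination, in which DBU removes the C3 proton α to the ketone and the enolate expels the C4 methoxide (anti to H3 in the drawn epimer, lost equally from the other), should give the enone conjugated with ring A, while any C2 epimer equilibrates through its enolate to the more stable trans arrangement and the non-acidic C1–H is untouched.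

Step 10
Reactants: 14 the heptamethyl ether of step 9
Product: 15 [(1R,2S)-6,7-dihydroxy-1-(4-hydroxyphenyl)-1,2-dihydronaphthalene-2,3-diyl]bis[(2,4-dihydroxyphenyl)methanone] (CNP0195549.2)
Conditions: BBr3 (excess), CH2Cl2, −78 °C to rt; then H2O
Reagents that add atoms: none
Why: Lewis acid cleavage of aryl methyl ethers (O-complexation by BBr3, bromide attack on the methyl group, hydrolysis of the aryl borates on work-up) should free all seven phenols without touching the two stereocentres, the ortho-methoxy groups next to the ketones going first through chelation.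

**Compound list**

1 | 2',4'-dimethoxyacetophenone | CC(=O)c1ccc(OC)cc1OC | starting material
2 | 4-methoxybenzaldehyde | COc1ccc(C=O)cc1 | starting material
3 | (E)-1-(2,4-dimethoxyphenyl)-3-(4-methoxyphenyl)prop-2-en-1-one | COc1ccc(/C=C/C(=O)c2ccc(OC)cc2OC)cc1 | intermediate
4 | 2-bromo-4,5-dimethoxybenzaldehyde | COc1cc(Br)c(C=O)cc1OC | starting material
5 | 1-bromo-2-(dimethoxymethyl)-4,5-dimethoxybenzene | COc1cc(Br)c(C(OC)OC)cc1OC | intermediate
6 | 2-[2-(dimethoxymethyl)-4,5-dimethoxyphenyl]-4,4,5,5-tetramethyl-1,3,2-dioxaborolane | COc1cc(B2OC(C)(C)C(C)(C)O2)c(C(OC)OC)cc1OC | intermediate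
7 | (3R)-3-[2-(dimethoxymethyl)-4,5-dimethoxyphenyl]-1-(2,4-dimethoxyphenyl)-3-(4-methoxyphenyl)propan-1-one | COc1ccc([C@@H](CC(=O)c2ccc(OC)cc2OC)c2cc(OC)c(OC)cc2C(OC)OC)cc1 | intermediate
8 | {[1-(2,4-dimethoxyphenyl)ethenyl]oxy}trimethylsilane | C=C(O[Si](C)(C)C)c1ccc(OC)cc1OC | intermediate
9 | (3R)-3-{2-[(1R)-3-(2,4-dimethoxyphenyl)-1-methoxy-3-oxopropyl]-4,5-dimethoxyphenyl}-1-(2,4-dimethoxyphenyl)-3-(4-methoxyphenyl)propan-1-one | COc1ccc([C@@H](CC(=O)c2ccc(OC)cc2OC)c2cc(OC)c(OC)cc2[C@H](OC)CC(=O)c2ccc(OC)cc2OC)cc1 | intermediate
10 | diisopropylsilyl bis(trifluoromethanesulfonate) | CC(C)[Si](OS(=O)(=O)C(F)(F)F)(OS(=O)(=O)C(F)(F)F)C(C)C | starting material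
11 | eleven-membered cyclic diisopropylsilylene bis(Z-enol ether) of 9 (1R,4R; Z,Z) | CC(C)[Si]1(C(C)C)O/C(c2ccc(OC)cc2OC)=C\[C@H](c2ccc(OC)cc2)c2cc(OC)c(OC)cc2[C@H](OC)/C=C(c2ccc(OC)cc2OC)\O1 | intermediate
12 | silicon-bridged bis(oxocarbenium) dication (13 with both carbonyl oxygens still joined through Si(iPr)2 in a seven-membered siladioxepane) | CC(C)[Si]1(C(C)C)[O+]=C(c2ccc(OC)cc2OC)[C@H]2[C@@H](OC)c3cc(OC)c(OC)cc3[C@@H](c3ccc(OC)cc3)[C@@H]2C(c2ccc(OC)cc2OC)=[O+]1 | intermediate (not isolated)
13 | [(1R,2S,3R,4R)-4,6,7-trimethoxy-1-(4-methoxyphenyl)-1,2,3,4-tetrahydronaphthalene-2,3-diyl]bis[(2,4-dimethoxyphenyl)methanone] | O=C([C@H]1[C@@H](OC)c2cc(OC)c(OC)cc2[C@@H](c2ccc(OC)cc2)[C@@H]1C(=O)c1ccc(OC)cc1OC)c1ccc(OC)cc1OC | intermediate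
14 | [(1R,2S)-6,7-dimethoxy-1-(4-methoxyphenyl)-1,2-dihydronaphthalene-2,3-diyl]bis[(2,4-dimethoxyphenyl)methanone] | O=C(C1=Cc2cc(OC)c(OC)cc2[C@@H](c2ccc(OC)cc2)[C@@H]1C(=O)c1ccc(OC)cc1OC)c1ccc(OC)cc1OC | intermediate
15 | [(1R,2S)-6,7-dihydroxy-1-(4-hydroxyphenyl)-1,2-dihydronaphthalene-2,3-diyl]bis[(2,4-dihydroxyphenyl)methanone] | O=C(C1=Cc2cc(O)c(O)cc2[C@@H](c2ccc(O)cc2)[C@@H]1C(=O)c1ccc(O)cc1O)c1ccc(O)cc1O | target

**Totals**

Total step count: 10. Longest linear sequence: 8 steps (4 → 5 → 6 → 7 → 9 → 11 → 13 → 14 → 15; steps 2, 3, 4, 6, 7, 8, 9, 10).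

**Steps most likely to fail**

Step 8 (the one step beyond known chemistry). The radical cation may be intercepted by methanol or lose silicon before the C2–C3 bond forms, which only returns the open diketone. The ring may also not bring C2 and C3 within bonding distance, or the electron-rich arenes and the product may be over-oxidised. The fallback sets out from 9 and comes back at 13. Double deprotonation with LiN(iPr)2 in THF at −78 °C should give the dilithium (Z,Z)-bis(enolate) F1. Its oxidation with anhydrous CuCl2 in DMF–THF at −78 °C is an intramolecular oxidative enolate coupling, a known way to close cyclic 1,4-diketones. The low temperature keeps the β-methoxy enolate from eliminating, and the C2/C3 isomers converge in step 9 as before.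

Step 7. Intermolecular silylation may outrun the second, ring-closing silylation and give oligomers, and the silyl triflate may ionise the benzylic methoxy group. The fallback sets out from 9 and comes back at 13. TBSOTf and Et3N in CH2Cl2 should give the open-chain bis(tert-butyldimethylsilyl) (Z,Z)-bis(enol ether) F2. Oxidation with (NH4)2Ce(NO3)6 and NaHCO3 in MeCN at −20 °C, the known intramolecular oxidative coupling of 1,ω-bis(silyl enol ethers), then closes ring B without any silicon bridge.

Step 4. Transmetalation of the ortho-branched, electron-rich boronate may be slow enough for protodeboronation to win, and the facial selectivity that fixes the absolute configuration may be insufficient. The fallback exchanges the roles of the two aryl groups; it sets out from 4 (with 1) and comes back at 7.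
- Claisen–Schmidt condensation of 4 with 1 (KOH, EtOH) should give (E)-3-(2-bromo-4,5-dimethoxyphenyl)-1-(2,4-dimethoxyphenyl)prop-2-en-1-one F3.
- Addition of unhindered 4-methoxyphenylboronic acid with [RhCl(C2H4)2]2 and the mirror-image diene (S,S)-Ph-bod* (Si face of C3, the same spatial result) should give (3R)-3-(2-bromo-4,5-dimethoxyphenyl)-1-(2,4-dimethoxyphenyl)-3-(4-methoxyphenyl)propan-1-one F4.
- Palladium-catalysed reductive carbonylation (Pd(OAc)2, di(1-adamantyl)-n-butylphosphine, CO/H2, N,N,N',N'-tetramethylethylenediamine, toluene, 100 °C) should give 2-[(1R)-3-(2,4-dimethoxyphenyl)-1-(4-methoxyphenyl)-3-oxopropyl]-4,5-dimethoxybenzaldehyde F5.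
- Selective acetalisation of the aldehyde under the conditions of step 2 returns 7.

Further compounds
F1 | step 8 | dilithium (Z,Z)-bis(enolate) of 9 | [Li+].[Li+].COc1ccc([C@@H](/C=C(\[O-])c2ccc(OC)cc2OC)c2cc(OC)c(OC)cc2[C@H](OC)/C=C(\[O-])c2ccc(OC)cc2OC)cc1
F2 | step 7 | bis(tert-butyldimethylsilyl) (Z,Z)-bis(enol ether) of 9 | COc1ccc([C@@H](/C=C(\O[Si](C)(C)C(C)(C)C)c2ccc(OC)cc2OC)c2cc(OC)c(OC)cc2[C@H](OC)/C=C(\O[Si](C)(C)C(C)(C)C)c2ccc(OC)cc2OC)cc1
F3 | step 4 | (E)-3-(2-bromo-4,5-dimethoxyphenyl)-1-(2,4-dimethoxyphenyl)prop-2-en-1-one | COc1cc(Br)c(/C=C/C(=O)c2ccc(OC)cc2OC)cc1OC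
F4 | step 4 | (3R)-3-(2-bromo-4,5-dimethoxyphenyl)-1-(2,4-dimethoxyphenyl)-3-(4-methoxyphenyl)propan-1-one | COc1ccc([C@@H](CC(=O)c2ccc(OC)cc2OC)c2cc(OC)c(OC)cc2Br)cc1
F5 | step 4 | 2-[(1R)-3-(2,4-dimethoxyphenyl)-1-(4-methoxyphenyl)-3-oxopropyl]-4,5-dimethoxybenzaldehyde | COc1ccc([C@@H](CC(=O)c2ccc(OC)cc2OC)c2cc(OC)c(OC)cc2C=O)cc1
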